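**Plan**

- Target 17 is 1-(5,8-dihydroxy-7-methoxy-2,2-dimethyl-2H-chromen-6-yl)-3-phenylpropan-1-one, an achiral molecule.
- Retrosynthesis: the C5/C8 hydroxyls are traced to a para pair of methyl ethers through the 5,8-quinone, and then the pyran C3=C4 bond is cut. Next come the C6–C(=O) bond (aryllithium plus aldehyde), the vinyl carbon on C4a (from a formyl group), the O1–C2 bond (phenol alkylation) and the aryl–CHO bond, back to 1,2,3,5-tetramethoxybenzene.
- Enabling feature: the pyran ring O1–C2–C3=C4–C4a–C8a holds its only alkene, cis C3=C4, between aryl carbon C4a and the quaternary C2(CH3)2 on O1. That is what ring-closing metathesis makes from an aryl vinyl group ortho to an aryl 2-methylbut-3-en-2-yl ether.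
- Forward: the benzene ring is substituted in place (CHO, free OH, Br), the tertiary allyl ether and the vinyl group are installed, and the 3-phenylpropanoyl chain is joined at C6. The pyran, the only ring made, then closes by metathesis, and the hydroquinone is unveiled last.
- Stereochemistry: none has to be set. The ring alkene is cis by necessity, and the carbinol centre of 13 is racemic and removed by oxidation.

Key step: step 9

Remark: the target has no stereocentre and is achiral, so the single-enantiomer requirement is met by the constitution alone.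

**Route**

Step 1
Reactants: 1 1,2,3,5-tetramethoxybenzene
Product: 3 2,3,4,6-tetramethoxybenzaldehyde, via iminium chloride 2 (not isolated)
Conditions: POCl3, DMF, 0 °C → 60 °C; then ice–H2O
Reagents that add atoms: N,N-dimethylformamide CN(C)C=O; water O
Why: Vilsmeier–Haack formylation, in which the chloroiminium electrophile attacks one of the two equivalent, strongly activated ring CH positions of the symmetric arene, and the deactivating iminium group should prevent a second formylation.

Step 2
Reactants: 3 2,3,4,6-tetramethoxybenzaldehyde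
Product: 5 2-hydroxy-3,4,6-trimethoxybenzaldehyde, via dichloroboron aryloxide 4 (not isolated)
Conditions: BCl3 (1.1 equiv), CH2Cl2, −78 → 0 °C; then H2O
Reagents that add atoms: none
Why: Chelation-controlled Lewis-acid ether cleavage, in which BCl3 bridges the aldehyde oxygen and an ortho methoxy oxygen, and of the two ortho methoxy groups the C2 one, twisted out of the ring plane by its neighbours (CHO and C3-OMe) and therefore the more basic, should lose its methyl to chloride, as is the rule for 2,3,4-tri- and 2,3,4,6-tetramethoxyaryl carbonyl compounds.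

Step 3
Reactants: 5 2-hydroxy-3,4,6-trimethoxybenzaldehyde
Product: 6 3-bromo-6-hydroxy-2,4,5-trimethoxybenzaldehyde
Conditions: NBS (1.0 equiv), MeCN, 0 °C
Reagents that add atoms: N-bromosuccinimide O=C1CCC(=O)N1Br
Why: Electrophilic aromatic bromination, which can only occur at the single remaining ring CH, para to the free phenol and flanked by two methoxy groups.

Step 4
Reactants: 6 3-bromo-6-hydroxy-2,4,5-trimethoxybenzaldehyde; 7 3-chloro-3-methylbut-1-yne
Product: 8 3-bromo-2,4,5-trimethoxy-6-(2-methylbut-3-yn-2-yloxy)benzaldehyde
Conditions: K2CO3, KI (cat.), CuI (cat.), acetone, reflux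
Reagents that add atoms: none
Why: Copper-catalysed O-propargylation of a phenoxide with a tertiary propargylic chloride (a Williamson-type etherification known for salicylaldehydes), which should leave the aldehyde and the aryl bromide untouched.

Step 5
Reactants: 8 3-bromo-2,4,5-trimethoxy-6-(2-methylbut-3-yn-2-yloxy)benzaldehyde
Product: 9 3-bromo-2,4,5-trimethoxy-6-(2-methylbut-3-en-2-yloxy)benzaldehyde
Conditions: H2 (1 atm), Lindlar catalyst, quinoline, EtOAc, rt
Reagents that add atoms: none
Why: Lindlar semi-hydrogenation, in which the poisoned palladium reduces the terminal alkyne to the alkene and stops, while the aryl bromide, the aldehyde and the aryl ether C–O bond are not reduced, the alkyne being the only unsaturated C–C bond present at this stage.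

Step 6
Reactants: 9 3-bromo-2,4,5-trimethoxy-6-(2-methylbut-3-en-2-yloxy)benzaldehyde
Product: 10 1-bromo-3-ethenyl-2,5,6-trimethoxy-4-(2-methylbut-3-en-2-yloxy)benzene
Conditions: Ph3PCH3Br, KOtBu, THF, 0 °C → rt
Reagents that add atoms: methyltriphenylphosphonium bromide C[P+](c1ccccc1)(c1ccccc1)c1ccccc1.[Br-]
Why: Wittig methylenation, in which the unstabilised ylide converts the hindered but non-enolisable aryl aldehyde into the styrene with the bromide and the allyl ether as spectators.

Step 7
Reactants: 10 1-bromo-3-ethenyl-2,5,6-trimethoxy-4-(2-methylbut-3-en-2-yloxy)benzene; 11 3-phenylpropanal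
Product: 13 racemic 1-[3-ethenyl-2,5,6-trimethoxy-4-(2-methylbut-3-en-2-yloxy)phenyl]-3-phenylpropan-1-ol, via aryllithium 12 (not isolated)
Conditions: n-BuLi, THF, −78 °C; then 11, −78 °C; H2O
Reagents that add atoms: none
Why: Bromine–lithium exchange followed by 1,2-addition to an aldehyde, where exchange at a bromide flanked by two coordinating methoxy groups should be faster at −78 °C than attack of butyllithium on the styrene, the substrate has no acidic hydrogen, and the new carbinol centre is left racemic because the next step removes it.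

Step 8
Reactants: 13 racemic 1-[3-ethenyl-2,5,6-trimethoxy-4-(2-methylbut-3-en-2-yloxy)phenyl]-3-phenylpropan-1-ol
Product: 14 1-[3-ethenyl-2,5,6-trimethoxy-4-(2-methylbut-3-en-2-yloxy)phenyl]-3-phenylpropan-1-one
Conditions: Dess–Martin periodinane, pyridine, CH2Cl2, 0 °C → rt
Reagents that add atoms: none
Why: Dess–Martin oxidation of the secondary benzylic alcohol to the aryl ketone under pyridine-buffered, near-neutral conditions that should spare the acid-labile tertiary allyl aryl ether and both alkenes.

Step 9
Reactants: 14 1-[3-ethenyl-2,5,6-trimethoxy-4-(2-methylbut-3-en-2-yloxy)phenyl]-3-phenylpropan-1-one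
Product: 15 1-(5,7,8-trimethoxy-2,2-dimethyl-2H-chromen-6-yl)-3-phenylpropan-1-one
Conditions: Grubbs second-generation catalyst (5 mol %), CH2Cl2 (0.005 M), 40 °C
Reagents that add atoms: none
Why: Ring-closing olefin metathesis, in which the ruthenium benzylidene exchanges onto one of the two terminal alkenes (most likely the aryl vinyl group, since the other sits on a quaternary carbon), the new alkylidene adds [2+2] to the second alkene within the molecule, and cycloreversion of the ruthenacyclobutane releases the chromene and a ruthenium methylidene that carries the chain, with ethene lost as the driving force. The closest known reaction is the ring-closing metathesis of 2-vinylaryl allyl and 1,1-dimethylallyl ethers to 2H-chromenes. The one ring formed is the six-membered pyran, closed by joining the two terminal alkene carbons so that the new C3=C4 bond lies inside the ring, where only the cis geometry is possible. No stereocentre is created. The step needs ring closure to win over intermolecular cross-metathesis and over loss or [3,3] shift of the tertiary allyl group, and high dilution, the gem-dimethyl group at C2, the fully substituted positions on both sides of the ether oxygen and the mild neutral conditions should secure this. The aryl ketone and the three methyl ethers do not react with the carbene.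

Step 10
Reactants: 15 1-(5,7,8-trimethoxy-2,2-dimethyl-2H-chromen-6-yl)-3-phenylpropan-1-one
Product: 16 7-methoxy-2,2-dimethyl-6-(3-phenylpropanoyl)-2H-chromene-5,8-dione
Conditions: (NH4)2Ce(NO3)6 (2.2 equiv), MeCN/H2O, 0 °C
Reagents that add atoms: water O
Why: Oxidative demethylation with cerium(IV), in which two one-electron oxidations of the electron-rich arene and attack of water at C5 and C8, the only para-related pair of methoxy-bearing carbons, expel two molecules of methanol and should give the para-quinone, as known for 5,8-dimethoxy-2H-chromenes, while the C7 methoxy group is retained.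

Step 11
Reactants: 16 7-methoxy-2,2-dimethyl-6-(3-phenylpropanoyl)-2H-chromene-5,8-dione
Product: 17 1-(5,8-dihydroxy-7-methoxy-2,2-dimethyl-2H-chromen-6-yl)-3-phenylpropan-1-one
Conditions: Na2S2O4, EtOAc/H2O, rt, under argon
Reagents that add atoms: none
Why: Two-electron quinone reduction by dithionite, which should give the hydroquinone without touching the ketone, the chromene alkene or the methyl ether, the C5 hydroxyl being held by a hydrogen bond to the ketone.

**Compound list**

1 | 1,2,3,5-tetramethoxybenzene | COc1cc(OC)c(OC)c(OC)c1 | starting material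
2 | N,N-dimethyl-1-(2,3,4,6-tetramethoxyphenyl)methaniminium chloride (formed in the flask) | C[N+](C)=Cc1c(OC)cc(OC)c(OC)c1OC.[Cl-] | intermediate
3 | 2,3,4,6-tetramethoxybenzaldehyde | O=Cc1c(OC)cc(OC)c(OC)c1OC | intermediate
4 | dichloro(2-formyl-3,5,6-trimethoxyphenoxy)borane (formed in the flask) | O=Cc1c(OC)cc(OC)c(OC)c1OB(Cl)Cl | intermediate
5 | 2-hydroxy-3,4,6-trimethoxybenzaldehyde | O=Cc1c(OC)cc(OC)c(OC)c1O | intermediate
6 | 3-bromo-6-hydroxy-2,4,5-trimethoxybenzaldehyde | O=Cc1c(OC)c(Br)c(OC)c(OC)c1O | intermediate
7 | 3-chloro-3-methylbut-1-yne | CC(C)(Cl)C#C | starting material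
8 | 3-bromo-2,4,5-trimethoxy-6-(2-methylbut-3-yn-2-yloxy)benzaldehyde | O=Cc1c(OC)c(Br)c(OC)c(OC)c1OC(C)(C)C#C | intermediate
9 | 3-bromo-2,4,5-trimethoxy-6-(2-methylbut-3-en-2-yloxy)benzaldehyde | O=Cc1c(OC)c(Br)c(OC)c(OC)c1OC(C)(C)C=C | intermediate
10 | 1-bromo-3-ethenyl-2,5,6-trimethoxy-4-(2-methylbut-3-en-2-yloxy)benzene | C=Cc1c(OC)c(Br)c(OC)c(OC)c1OC(C)(C)C=C | intermediate
11 | 3-phenylpropanal | O=CCCc1ccccc1 | starting material
12 | [3-ethenyl-2,5,6-trimethoxy-4-(2-methylbut-3-en-2-yloxy)phenyl]lithium (formed in the flask) | [Li]c1c(OC)c(C=C)c(OC(C)(C)C=C)c(OC)c1OC | intermediate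
13 | racemic 1-[3-ethenyl-2,5,6-trimethoxy-4-(2-methylbut-3-en-2-yloxy)phenyl]-3-phenylpropan-1-ol | C=Cc1c(OC)c(C(O)CCc2ccccc2)c(OC)c(OC)c1OC(C)(C)C=C | intermediate
14 | 1-[3-ethenyl-2,5,6-trimethoxy-4-(2-methylbut-3-en-2-yloxy)phenyl]-3-phenylpropan-1-one | C=Cc1c(OC)c(C(=O)CCc2ccccc2)c(OC)c(OC)c1OC(C)(C)C=C | intermediate
15 | 1-(5,7,8-trimethoxy-2,2-dimethyl-2H-chromen-6-yl)-3-phenylpropan-1-one | COc1c(C(=O)CCc2ccccc2)c(OC)c(OC)c2OC(C)(C)C=Cc12 | intermediate
16 | 7-methoxy-2,2-dimethyl-6-(3-phenylpropanoyl)-2H-chromene-5,8-dione | COC1=C(C(=O)CCc2ccccc2)C(=O)C2=C(OC(C)(C)C=C2)C1=O | intermediate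
17 | 1-(5,8-dihydroxy-7-methoxy-2,2-dimethyl-2H-chromen-6-yl)-3-phenylpropan-1-one (Flemistrictin D, achiral) | COc1c(O)c2c(c(O)c1C(=O)CCc1ccccc1)C=CC(C)(C)O2 | target

**Step count**

Total steps: 11. Longest linear sequence: 11 steps, from 1 to 17.

**Steps most likely to fail, with fallbacks**

Step 4. The phenoxide of 6 is held in a hydrogen bond to the ortho aldehyde and is flanked on both sides, so O-alkylation by the tertiary electrophile may stall while 7 is consumed by dehydrochlorination. The fallback sets out from 6 and removes the carbonyl first. Methylenation with excess Ph3P=CH2 (the first equivalent forms the phenoxide) should give 4-bromo-2-ethenyl-3,5,6-trimethoxyphenol F1, whose phenol is no longer tied to a carbonyl. Copper-catalysed propargylation of this phenol with 7 (CuCl2 cat., DBU, MeCN, 0 °C) should give 1-bromo-3-ethenyl-2,5,6-trimethoxy-4-(2-methylbut-3-yn-2-yloxy)benzene F2. Lindlar semi-hydrogenation of the alkyne, which is reduced faster than the styrene, returns to the route at 10.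

Step 9. Both alkenes are hindered, so initiation may be slow enough for the catalyst to decay to ruthenium hydrides, which would isomerise the terminal alkenes or cleave the tertiary allyl ether before the ring closes. The fallback sets out from 6 and closes the pyran without a metal carbene. Addition of 2-methylprop-1-enylmagnesium bromide (3 equiv, THF, 0 °C) to the aldehyde should give racemic 4-bromo-2-(1-hydroxy-3-methylbut-2-en-1-yl)-3,5,6-trimethoxyphenol F3. Warming in toluene with a trace of acid dehydrates it to the ortho-quinone methide 4-bromo-2,3,5-trimethoxy-6-(3-methylbut-2-en-1-ylidene)cyclohexa-2,4-dien-1-one F4, which is not isolated and closes by oxa-6π electrocyclisation to 6-bromo-5,7,8-trimethoxy-2,2-dimethyl-2H-chromene F5. Bromine–lithium exchange (n-BuLi, THF, −78 °C) gives (5,7,8-trimethoxy-2,2-dimethyl-2H-chromen-6-yl)lithium F6, which adds to 11 to give racemic 1-(5,7,8-trimethoxy-2,2-dimethyl-2H-chromen-6-yl)-3-phenylpropan-1-ol F7. Dess–Martin oxidation of this alcohol comes back to the route at 15.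

Step 10. The one-electron oxidant may not stay on the arene: the chromene alkene can be attacked, or water may enter at C7 instead of C5 and lead to loss of the wrong methyl group and an ortho-quinone. The fallback sets out from 15 and replaces the chemical oxidant by an electrode. Anodic oxidation in methanolic KOH (Pt anode, undivided cell, 0 °C) should add methoxide across the para positions C5 and C8 to give the quinone bis(dimethyl ketal) 1-(5,5,7,8,8-pentamethoxy-2,2-dimethyl-5,8-dihydro-2H-chromen-6-yl)-3-phenylpropan-1-one F8. Brief hydrolysis with dilute aqueous acid in acetone unmasks both carbonyls and comes back to the route at 16.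

**Further compounds**

F1 | step 4 | 4-bromo-2-ethenyl-3,5,6-trimethoxyphenol | C=Cc1c(OC)c(Br)c(OC)c(OC)c1O
F2 | step 4 | 1-bromo-3-ethenyl-2,5,6-trimethoxy-4-(2-methylbut-3-yn-2-yloxy)benzene | C=Cc1c(OC)c(Br)c(OC)c(OC)c1OC(C)(C)C#C
F3 | step 9 | racemic 4-bromo-2-(1-hydroxy-3-methylbut-2-en-1-yl)-3,5,6-trimethoxyphenol | CC(C)=CC(O)c1c(OC)c(Br)c(OC)c(OC)c1O
F4 | step 9 | 4-bromo-2,3,5-trimethoxy-6-(3-methylbut-2-en-1-ylidene)cyclohexa-2,4-dien-1-one | CC(C)=CC=C1C(OC)=C(Br)C(OC)=C(OC)C1=O
F5 | step 9 | 6-bromo-5,7,8-trimethoxy-2,2-dimethyl-2H-chromene | COc1c(Br)c(OC)c(OC)c2OC(C)(C)C=Cc12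
F6 | step 9 | (5,7,8-trimethoxy-2,2-dimethyl-2H-chromen-6-yl)lithium | [Li]c1c(OC)c2C=CC(C)(C)Oc2c(OC)c1OC
F7 | step 9 | racemic 1-(5,7,8-trimethoxy-2,2-dimethyl-2H-chromen-6-yl)-3-phenylpropan-1-ol | COc1c(C(O)CCc2ccccc2)c(OC)c(OC)c2OC(C)(C)C=Cc12
F8 | step 10 | 1-(5,5,7,8,8-pentamethoxy-2,2-dimethyl-5,8-dihydro-2H-chromen-6-yl)-3-phenylpropan-1-one | COC1=C(C(=O)CCc2ccccc2)C(OC)(OC)C2=C(OC(C)(C)C=C2)C1(OC)OC
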